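**Retrosynthetic overview**
1. Target 35 ← tetraol 34 ← carbinol 33 ← ketone 32: the last operations are equatorial methyl addition to the benzoxepine C7 ketone, desilylation and oxidation of the two secondary alcohols.
2. 32 ← acyclic bis-epoxy (Z)-silyl enol ether 30 by one cascade that forms O1–C2 (oxepane) and then C5a–C6 (cyclohexane, closed last), setting C5a, C6 and the trans ring fusion.
3. Enabling feature: in the perhydro-1-benzoxepine the ring oxygen on C9a is vicinal and anti to the new bond at the methyl-bearing C5a, the C3 oxygen is vicinal to O1–C2(Me)2, and the C7 carbinol carbon is next to C6. This is the pattern of two (E)-alkene epoxides of a geranyl chain opened in sequence and terminated by a ketone enol ether.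
4. 30 ← cross-metathesis of allyl-hydroazulene 22 with diepoxy vinyl ketone 28 (from geranyl bromide by Shi epoxidation), then 1,4-hydrosilylation.
5. 22 ← (R)-linalool: Pauson–Khand reaction (cyclopentane plus a temporary cyclopentenone), reductive methylation, two-carbon ring expansion to the seven-membered ring, Stork–Danheiser allylation, reductive Mannich methylenation. Ring order: cyclopentane, cycloheptane, oxepane, cyclohexane.

Key step: step 21

Remarks on the chemistry
- Locants: the hydroazulene is numbered as azulene (C1 carbinol carbon, C3a/C8a ring fusion, C4 gem-dimethyl, C5 side chain, C6 methylene carbon, C7 carbonyl carbon). The ether bicycle is numbered as 1-benzoxepine (O1, C2 gem-dimethyl, C3 carbonyl, C5a angular methyl, C6 side chain, C7 carbinol, C9a).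
- The hydroazulene C7 carbinol centre made in step 14 is oxidised again in step 24. It is carried as formed and drawn without a descriptor, as are centres that vanish in the next operation (in 15, 18, 19).
- (R)-Linalool, (E)-geranyl bromide and the D-fructose-derived Shi ketone are assumed to be commercial in high isomeric purity.

**Route**

Step 1
Reactants: 1 (R)-linalool
Product: 2 (R)-linalyl tert-butyldimethylsilyl ether
Conditions: TBSOTf, 2,6-lutidine, CH2Cl2, 0 °C
Reagents that add atoms: tert-butyldimethylsilyl triflate, CC(C)(C)[Si](C)(C)OS(=O)(=O)C(F)(F)F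
Why: Silyl triflate with a hindered pyridine base silylates tertiary alcohols (silyl ether protection) and leaves the carbinol stereocentre untouched.

Step 2
Reactants: 2 (R)-linalyl tert-butyldimethylsilyl ether
Product: 3 (4R)-4-(tert-butyldimethylsilyloxy)-4-methylhex-5-enal
Conditions: O3, CH2Cl2/MeOH, pyridine, −78 °C (Sudan red 7B end point); then Me2S
Reagents that add atoms: ozone, [O-][O+]=O
Why: Ozonolysis with reductive work-up should cleave only the electron-rich trisubstituted alkene, because the vinyl group beside the silyloxy-bearing quaternary carbon reacts much more slowly.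

Step 3
Reactants: 3 (4R)-4-(tert-butyldimethylsilyloxy)-4-methylhex-5-enal
Product: 4 (3R)-7,7-dibromo-3-(tert-butyldimethylsilyloxy)-3-methylhepta-1,6-diene
Conditions: CBr4, PPh3, CH2Cl2, 0 °C
Reagents that add atoms: carbon tetrabromide, BrC(Br)(Br)Br
Why: First stage of the Corey–Fuchs alkyne synthesis (dibromo-olefination of an aldehyde by the phosphorus ylide from CBr4/PPh3).

Step 4
Reactants: 4 (3R)-7,7-dibromo-3-(tert-butyldimethylsilyloxy)-3-methylhepta-1,6-diene
Product: 6 (3R)-3-(tert-butyldimethylsilyloxy)-3-methyloct-1-en-6-yne, via lithium acetylide 5 (not isolated)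
Conditions: n-BuLi (2.1 equiv), THF, −78 °C; then MeI, −78 °C to rt
Reagents that add atoms: iodomethane, CI
Why: Second stage of the Corey–Fuchs sequence (Br/Li exchange, Fritsch–Buttenberg–Wiechell rearrangement, deprotonation) followed by C-methylation of the acetylide.

Step 5
Reactants: 6 (3R)-3-(tert-butyldimethylsilyloxy)-3-methyloct-1-en-6-yne
Product: 7 (6R,6aR)-6-(tert-butyldimethylsilyloxy)-3,6-dimethyl-4,5,6,6a-tetrahydropentalen-2(1H)-one (6-OTBS cis to H-6a)
Conditions: Co2(CO)8 (10 mol %), tetramethylthiourea (60 mol %), CO (1 atm), benzene, 70 °C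
Reagents that add atoms: carbon monoxide, [C-]#[O+]
Why: Intramolecular Pauson–Khand reaction of a 1,6-enyne closes both five-membered rings, and the ring-fusion hydrogen should end cis to the silyloxy group because the bulkier OTBS avoids the endo position that faces the cobalt-bound alkene terminus during insertion.

Step 6
Reactants: 7 (6R,6aR)-6-(tert-butyldimethylsilyloxy)-3,6-dimethyl-4,5,6,6a-tetrahydropentalen-2(1H)-one
Product: 9 (3aR,4R,6aR)-4-(tert-butyldimethylsilyloxy)-1,1,4-trimethylhexahydropentalen-2(1H)-one (cis-fused), via lithium enolate 8 (not isolated)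
Conditions: Li, NH3(l)/THF, t-BuOH (1 equiv), −78 °C; then MeI, −78 to 0 °C
Reagents that add atoms: iodomethane, CI
Why: Dissolving-metal reduction of the enone followed by trapping of the regiospecific enolate (reductive alkylation) builds the gem-dimethyl carbon, and protonation at the ring-fusion carbon can only give the strain-free cis-bicyclo[3.3.0]octane.

Step 7
Reactants: 9 (3aR,4R,6aR)-4-(tert-butyldimethylsilyloxy)-1,1,4-trimethylhexahydropentalen-2(1H)-one
Product: 10 trimethylsilyl enol ether of 9 (C2=C3 enol ether)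
Conditions: Me3SiOTf, Et3N, CH2Cl2, 0 °C
Reagents that add atoms: trimethylsilyl triflate, C[Si](C)(C)OS(=O)(=O)C(F)(F)F
Why: Soft enolisation/silylation gives a single regioisomer because the other α-carbon is quaternary.

Step 8
Reactants: 10 trimethylsilyl enol ether of 9
Product: 11 dichlorocyclobutanone adduct (2,2-dichloro-3-silyloxycyclobutanone fused across the former enol ether bond)
Conditions: Cl2CHCOCl, Et3N, hexane, rt (slow addition)
Reagents that add atoms: dichloroacetyl chloride (source of dichloroketene), ClC(Cl)C(=O)Cl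
Why: Ketene–silyl enol ether [2+2] cycloaddition, in which the ketene carbonyl carbon bonds to the nucleophilic CH of the enol ether; dichloroketene is small and electrophilic enough to add to fully substituted alkenes, and the two new centres (convex-face addition expected) are lost in step 9.

Step 9
Reactants: 11 dichlorocyclobutanone adduct
Product: 13 (1R)-1-(tert-butyldimethylsilyloxy)-1,4,4-trimethyloctahydroazulene-5,7-dione (cis-fused; 1-OTBS cis to H-8a), via dechlorinated cyclobutanone 12 (not isolated)
Conditions: Zn, AcOH, i-PrOH/H2O, 0 °C to rt; then 80 °C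
Reagents that add atoms: none
Why: Reductive dechlorination followed by acid-mediated desilylative retro-aldol opening of the β-silyloxy cyclobutanone at the bond shared by the two rings is the known two-carbon ring expansion of cyclopentanones to cycloheptane-1,3-diones; acid is used because it is reported to favour this cleavage, and the tertiary TBS ether should survive.

Step 10
Reactants: 13 (1R)-1-(tert-butyldimethylsilyloxy)-1,4,4-trimethyloctahydroazulene-5,7-dione
Product: 14 7-methoxy enone (vinylogous ester with the free carbonyl at C5 next to the gem-dimethyl carbon)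
Conditions: HC(OMe)3, camphorsulfonic acid (cat.), MeOH, rt
Reagents that add atoms: trimethyl orthoformate, COC(OC)OC
Why: Acid-catalysed enol etherification of a cyclic 1,3-dione takes place at the less hindered carbonyl (C7), as with 4,4-dimethylcyclohexane-1,3-dione, leaving the C5 carbonyl next to the quaternary carbon.

Step 11
Reactants: 14 7-methoxy enone
Product: 16 5-allyl-1-(tert-butyldimethylsilyloxy)-1,4,4-trimethyl-2,3,3a,4,8,8a-hexahydroazulen-7(1H)-one (cis-fused), via magnesium alkoxide 15 (not isolated)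
Conditions: CH2=CHCH2MgBr, THF, −78 to 0 °C; then 1 M HCl, THF, 0 °C
Reagents that add atoms: allylmagnesium bromide, C=CC[Mg]Br; water, O
Why: Stork–Danheiser transposition (1,2-addition of the unhindered allyl Grignard reagent to the vinylogous ester carbonyl, then acid hydrolysis and loss of water) gives the enone with the allyl group at C5 and the carbonyl at C7.

Step 12
Reactants: 16 5-allyl enone
Product: 18 Mannich base (6-dimethylaminomethyl-5-allyl ketone; H-5 cis to H-3a and H-8a), via lithium enolate 17 (not isolated)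
Conditions: Li, NH3(l)/THF, t-BuOH (1 equiv), −78 °C; NH3 removed; then CH2=NMe2+ I−, THF, −78 °C to rt
Reagents that add atoms: N,N-dimethylmethyleneiminium iodide (Eschenmoser's salt), C=[N+](C)C.[I-]
Why: Dissolving-metal reduction of the β,β-disubstituted enone gives the C6–C7 enolate regiospecifically for Mannich trapping, and protonation at C5 is expected from the convex face (the face of the ring-fusion hydrogens), which leaves the allyl group pseudo-equatorial and 1,3-cis to the cyclopentane bond at C3a.

Step 13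
Reactants: 18 Mannich base
Product: 20 5-allyl-6-methylene ketone (α-methylene ketone), via ammonium iodide 19 (not isolated)
Conditions: MeI, CH2Cl2, rt; then NaHCO3 (aq), rt
Reagents that add atoms: none
Why: Quaternisation and E1cB elimination of the Mannich base is the standard regiospecific α-methylenation of a ketone; C5 is not acidified and keeps its configuration.

Step 14
Reactants: 20 5-allyl-6-methylene ketone
Product: 21 allylic alcohol (6-methylene-7-ol)
Conditions: NaBH4, CeCl3·7H2O, MeOH, −78 °C
Reagents that add atoms: none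
Why: Luche reduction gives clean 1,2-reduction of the α-methylene ketone, which masks the enone for the following steps; the new centre is of no consequence.

Step 15
Reactants: 21 allylic alcohol
Product: 22 5-allyl-1,7-bis(tert-butyldimethylsilyloxy)-1,4,4-trimethyl-6-methylenedecahydroazulene (cis-fused; H-3a, H-5, H-8a and 1-OTBS on one face)
Conditions: TBSCl, imidazole, DMF, rt
Reagents that add atoms: tert-butyldimethylsilyl chloride, CC(C)(C)[Si](C)(C)Cl
Why: Standard silylation of a secondary allylic alcohol.

Step 16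
Reactants: 23 (E)-geranyl bromide; 24 N-methoxy-N-methylacetamide
Product: 26 (4E)-N-methoxy-N,5,9-trimethyldeca-4,8-dienamide, via amide enolate 25 (not isolated)
Conditions: LiN(i-Pr)2, THF/DMPU, −78 °C; then 23, −78 to −30 °C
Reagents that add atoms: none
Why: SN2 alkylation of an amide enolate with a primary allylic bromide, which keeps the (E)-alkene geometry.

Step 17
Reactants: 26 (4E)-N-methoxy-N,5,9-trimethyldeca-4,8-dienamide
Product: 27 (4R,5R,8R)-4,5:8,9-diepoxy-N-methoxy-N,5,9-trimethyldecanamide
Conditions: D-fructose-derived Shi ketone (30 mol % per alkene), KHSO5 (as 2KHSO5·KHSO4·K2SO4), K2CO3, Bu4NHSO4, MeCN/CH2(OMe)2/aq. Na2B4O7 buffer, 0 °C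
Reagents that add atoms: potassium peroxymonosulfate, [K+].[O-]S(=O)(=O)OO
Why: Shi asymmetric epoxidation; the chiral dioxirane attacks both trisubstituted alkenes in the same sense through the spiro transition state, which should give the (R,R)-internal and (R)-terminal epoxides.

Step 18
Reactants: 27 (4R,5R,8R)-4,5:8,9-diepoxy-N-methoxy-N,5,9-trimethyldecanamide
Product: 28 (6R,7R,10R)-6,7:10,11-diepoxy-7,11-dimethyldodec-1-en-3-one
Conditions: CH2=CHMgBr, THF, −78 to 0 °C; inverse quench into cold aq. NH4Cl
Reagents that add atoms: vinylmagnesium bromide, C=C[Mg]Br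
Why: Weinreb ketone synthesis; the chelated tetrahedral adduct prevents over-addition and trisubstituted epoxides tolerate the Grignard reagent at low temperature.

Step 19
Reactants: 22 bis-silyl allyl-hydroazulene; 28 (6R,7R,10R)-6,7:10,11-diepoxy-7,11-dimethyldodec-1-en-3-one
Product: 29 (E)-enone (hydroazulene C5–CH2–CH=CH–C(=O)– bis-epoxide chain)
Conditions: second-generation Hoveyda–Grubbs catalyst (5 mol %), 28 (2.5 equiv), CH2Cl2, 40 °C
Reagents that add atoms: none
Why: Olefin cross-metathesis of a terminal alkene with a vinyl ketone is selective for the (E)-enone, while the hindered 1,1-disubstituted exocyclic alkene and the epoxides are spectators.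

Step 20
Reactants: 29 (E)-enone
Product: 30 (Z)-triethylsilyl enol ether
Conditions: RhCl(PPh3)3 (2 mol %), Et3SiH, THF, 50 °C
Reagents that add atoms: triethylsilane, CC[SiH](CC)CC
Why: Rhodium-catalysed 1,4-hydrosilylation of an enone with a monohydrosilane fixes the enol ether regiochemistry toward the side chain and is expected to give mainly the (Z)-isomer.

Step 21
Reactants: 30 (Z)-triethylsilyl enol ether
Product: 32 trans-fused 3-(trimethylsilyloxy)-2,2,5a-trimethyl-6-[2-(hydroazulenyl)ethyl]octahydro-1-benzoxepin-7-one, via epoxonium triflate 31 (not isolated)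
Conditions: Me3SiOTf (1.2 equiv), 2,6-di-tert-butyl-4-methylpyridine, CH2Cl2, −78 °C; then NaHCO3 (aq)
Reagents that add atoms: trimethylsilyl triflate, C[Si](C)(C)OS(=O)(=O)C(F)(F)F
Why: Me3SiOTf silylates the terminal epoxide, whose tertiary carbon C2 is attacked by the oxygen of the neighbouring epoxide to give the bicyclic epoxonium ion 31, and the (Z)-silyl enol ether then opens this ion at its tertiary carbon C5a with loss of the triethylsilyl group to unveil the C7 ketone. The closest known reaction type is the silyl-triflate-triggered tandem oxa/carbacyclisation of 1,5-diepoxides terminated by a silyl enol ether, which gives trans-fused oxepane–cyclohexanones. The oxepane closes first by endo attack of oxygen at the tertiary epoxide carbon (O1 is left bridging C2 and C9a once the O–C5a bond breaks), and the cyclohexane closes last by 6-endo attack of the enol ether carbon on C5a through a chair transition state. C5a is set by inversion at the (R)-epoxide carbon and C9a keeps the Shi epoxide configuration, so the fusion is trans with the angular methyl anti to H-9a; C6 is set by the (Z)-enol ether geometry, which places the side chain equatorial, and being α to the new ketone it could also be corrected by equilibration; C3 keeps its epoxide configuration and is oxidised later. The step needs attack at the tertiary carbon in both openings, which the trisubstituted epoxides secure, and C- rather than O-alkylation of the enol ether, which the six-membered chair and the non-nucleophilic base favour. The tertiary and allylic silyl ethers and the hindered exocyclic alkene should be inert at −78 °C.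

Step 22
Reactants: 32 tricyclic C7 ketone
Product: 33 C7 tertiary carbinol (7-OH axial and cis to the 5a-methyl; 7-methyl equatorial)
Conditions: MeMgBr, CeCl3, THF, −78 to 0 °C
Reagents that add atoms: methylmagnesium bromide, C[Mg]Br
Why: Organocerium-type 1,2-addition suppresses enolisation, and the axial angular methyl at C5a blocks axial approach, so equatorial attack should give the axial alcohol required.

Step 23
Reactants: 33 C7 tertiary carbinol
Product: 34 tetraol (hydroazulene 1,7-diol and benzoxepine 3,7-diol)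
Conditions: Bu4NF, THF, 50 °C
Reagents that add atoms: none
Why: Fluoride-mediated cleavage of the trimethylsilyl ether and both TBS ethers on a substrate that has no base-sensitive carbonyl group at this stage.

Step 24
Reactants: 34 tetraol
Product: 35 target CNP0316622.2
Conditions: Dess–Martin periodinane, NaHCO3, CH2Cl2, rt
Reagents that add atoms: none
Why: Dess–Martin oxidation converts both secondary alcohols (allylic C7 of the hydroazulene to the α-methylene ketone, C3 of the benzoxepine to the ketone) and cannot oxidise the two tertiary alcohols.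

**Compound list**
1 | (R)-linalool | CC(C)=CCC[C@@](C=C)(C)O | starting material
2 | (R)-linalyl tert-butyldimethylsilyl ether | CC(C)=CCC[C@@](C=C)(C)O[Si](C)(C)C(C)(C)C | intermediate
3 | (4R)-4-(tert-butyldimethylsilyloxy)-4-methylhex-5-enal | O=CCC[C@@](C=C)(C)O[Si](C)(C)C(C)(C)C | intermediate
4 | (3R)-7,7-dibromo-3-(tert-butyldimethylsilyloxy)-3-methylhepta-1,6-diene | BrC(Br)=CCC[C@@](C=C)(C)O[Si](C)(C)C(C)(C)C | intermediate
5 | lithium acetylide from 4 (not isolated) | [Li]C#CCC[C@@](C=C)(C)O[Si](C)(C)C(C)(C)C | intermediate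
6 | (3R)-3-(tert-butyldimethylsilyloxy)-3-methyloct-1-en-6-yne | CC#CCC[C@@](C=C)(C)O[Si](C)(C)C(C)(C)C | intermediate
7 | (6R,6aR)-6-(tert-butyldimethylsilyloxy)-3,6-dimethyl-4,5,6,6a-tetrahydropentalen-2(1H)-one | O=C1C[C@@H]2C(=C1C)CC[C@@]2(C)O[Si](C)(C)C(C)(C)C | intermediate
8 | lithium enolate from reduction of 7 (not isolated) | [Li]OC=1C[C@@H]2[C@@H](CC[C@@]2(C)O[Si](C)(C)C(C)(C)C)C=1C | intermediate
9 | (3aR,4R,6aR)-4-(tert-butyldimethylsilyloxy)-1,1,4-trimethylhexahydropentalen-2(1H)-one, cis-fused | O=C1C[C@@H]2[C@@H](CC[C@@]2(C)O[Si](C)(C)C(C)(C)C)C1(C)C | intermediate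
10 | trimethylsilyl enol ether of 9 | C[Si](C)(C)OC1=C[C@@H]2[C@@H](CC[C@@]2(C)O[Si](C)(C)C(C)(C)C)C1(C)C | intermediate
11 | dichlorocyclobutanone adduct of 10 (ketene added on the convex face) | C[Si](C)(C)O[C@@]12C(Cl)(Cl)C(=O)[C@@H]1[C@@H]3[C@@H](CC[C@@]3(C)O[Si](C)(C)C(C)(C)C)C2(C)C | intermediate
12 | dechlorinated silyloxycyclobutanone (not isolated) | C[Si](C)(C)O[C@@]12CC(=O)[C@@H]1[C@@H]3[C@@H](CC[C@@]3(C)O[Si](C)(C)C(C)(C)C)C2(C)C | intermediate
13 | (1R)-1-(tert-butyldimethylsilyloxy)-1,4,4-trimethyloctahydroazulene-5,7-dione, cis-fused, 1-OTBS cis to H-8a | O=C1CC(=O)C[C@@H]2[C@@H](CC[C@@]2(C)O[Si](C)(C)C(C)(C)C)C1(C)C | intermediate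
14 | 1-(tert-butyldimethylsilyloxy)-7-methoxy-1,4,4-trimethyl-2,3,3a,4,8,8a-hexahydroazulen-5(1H)-one, cis-fused | O=C1C=C(OC)C[C@@H]2[C@@H](CC[C@@]2(C)O[Si](C)(C)C(C)(C)C)C1(C)C | intermediate
15 | bromomagnesium alkoxide of the 5-allyl-5-hydroxy-7-methoxy adduct (not isolated; C5 undefined) | C=CCC1(O[Mg]Br)C=C(OC)C[C@@H]2[C@@H](CC[C@@]2(C)O[Si](C)(C)C(C)(C)C)C1(C)C | intermediate
16 | 5-allyl-1-(tert-butyldimethylsilyloxy)-1,4,4-trimethyl-2,3,3a,4,8,8a-hexahydroazulen-7(1H)-one, cis-fused | C=CCC1=CC(=O)C[C@@H]2[C@@H](CC[C@@]2(C)O[Si](C)(C)C(C)(C)C)C1(C)C | intermediate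
17 | lithium C6–C7 enolate from reduction of 16 (not isolated) | C1=C(O[Li])C[C@@H]2[C@@H](CC[C@@]2(C)O[Si](C)(C)C(C)(C)C)C(C)(C)[C@H]1CC=C | intermediate
18 | Mannich base: 5-allyl-6-(dimethylaminomethyl)-1-(tert-butyldimethylsilyloxy)-1,4,4-trimethyloctahydroazulen-7-one (C6 undefined) | CN(C)CC1C(=O)C[C@@H]2[C@@H](CC[C@@]2(C)O[Si](C)(C)C(C)(C)C)C(C)(C)[C@H]1CC=C | intermediate
19 | trimethylammonium iodide of 18 (not isolated) | C[N+](C)(C)CC1C(=O)C[C@@H]2[C@@H](CC[C@@]2(C)O[Si](C)(C)C(C)(C)C)C(C)(C)[C@H]1CC=C.[I-] | intermediate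
20 | 5-allyl-1-(tert-butyldimethylsilyloxy)-1,4,4-trimethyl-6-methyleneoctahydroazulen-7-one | C=C1C(=O)C[C@@H]2[C@@H](CC[C@@]2(C)O[Si](C)(C)C(C)(C)C)C(C)(C)[C@H]1CC=C | intermediate
21 | 5-allyl-1-(tert-butyldimethylsilyloxy)-1,4,4-trimethyl-6-methylenedecahydroazulen-7-ol (C7 undefined) | C=C1C(O)C[C@@H]2[C@@H](CC[C@@]2(C)O[Si](C)(C)C(C)(C)C)C(C)(C)[C@H]1CC=C | intermediate
22 | 5-allyl-1,7-bis(tert-butyldimethylsilyloxy)-1,4,4-trimethyl-6-methylenedecahydroazulene (C7 undefined) | C=C1C(O[Si](C)(C)C(C)(C)C)C[C@@H]2[C@@H](CC[C@@]2(C)O[Si](C)(C)C(C)(C)C)C(C)(C)[C@H]1CC=C | intermediate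
23 | (E)-geranyl bromide | CC(C)=CCC/C(C)=C/CBr | starting material
24 | N-methoxy-N-methylacetamide | CC(=O)N(C)OC | starting material
25 | lithium enolate of 24 (not isolated) | C=C(O[Li])N(C)OC | intermediate
26 | (4E)-N-methoxy-N,5,9-trimethyldeca-4,8-dienamide | CC(C)=CCC/C(C)=C/CCC(=O)N(C)OC | intermediate
27 | (4R,5R,8R)-4,5:8,9-diepoxy-N-methoxy-N,5,9-trimethyldecanamide | CON(C)C(=O)CC[C@H]1O[C@]1(C)CC[C@H]1OC1(C)C | intermediate
28 | (6R,7R,10R)-6,7:10,11-diepoxy-7,11-dimethyldodec-1-en-3-one | C=CC(=O)CC[C@H]1O[C@]1(C)CC[C@H]1OC1(C)C | intermediate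
29 | (E)-enone from cross-metathesis of 22 and 28 | C=C1C(O[Si](C)(C)C(C)(C)C)C[C@@H]2[C@@H](CC[C@@]2(C)O[Si](C)(C)C(C)(C)C)C(C)(C)[C@H]1C/C=C/C(=O)CC[C@H]1O[C@]1(C)CC[C@H]1OC1(C)C | intermediate
30 | (Z)-triethylsilyl enol ether of the saturated bis-epoxy ketone | C=C1C(O[Si](C)(C)C(C)(C)C)C[C@@H]2[C@@H](CC[C@@]2(C)O[Si](C)(C)C(C)(C)C)C(C)(C)[C@H]1CC/C=C(\O[Si](CC)(CC)CC)CC[C@H]1O[C@]1(C)CC[C@H]1OC1(C)C | intermediate
31 | bicyclic epoxonium triflate (not isolated) | C=C1C(O[Si](C)(C)C(C)(C)C)C[C@@H]2[C@@H](CC[C@@]2(C)O[Si](C)(C)C(C)(C)C)C(C)(C)[C@H]1CC/C=C(\O[Si](CC)(CC)CC)CC[C@H]1[O+]2C(C)(C)[C@H](O[Si](C)(C)C)CC[C@]12C.[O-]S(=O)(=O)C(F)(F)F | intermediate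
32 | trans-fused 3-(trimethylsilyloxy)octahydro-1-benzoxepin-7-one carrying the bis-silyl hydroazulenylethyl chain at C6 | C=C1C(O[Si](C)(C)C(C)(C)C)C[C@@H]2[C@@H](CC[C@@]2(C)O[Si](C)(C)C(C)(C)C)C(C)(C)[C@H]1CC[C@@H]1[C@@]2(C)CC[C@@H](O[Si](C)(C)C)C(C)(C)O[C@@H]2CCC1=O | intermediate
33 | C7 tertiary carbinol (7-methyl equatorial, 7-OH axial) | C=C1C(O[Si](C)(C)C(C)(C)C)C[C@@H]2[C@@H](CC[C@@]2(C)O[Si](C)(C)C(C)(C)C)C(C)(C)[C@H]1CC[C@@H]1[C@@]2(C)CC[C@@H](O[Si](C)(C)C)C(C)(C)O[C@@H]2CC[C@]1(C)O | intermediate
34 | tetraol | C=C1C(O)C[C@@H]2[C@@H](CC[C@@]2(C)O)C(C)(C)[C@H]1CC[C@@H]1[C@@]2(C)CC[C@@H](O)C(C)(C)O[C@@H]2CC[C@]1(C)O | intermediate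
35 | target CNP0316622.2 | C=C1C(=O)C[C@@H]2[C@@H](CC[C@@]2(C)O)C(C)(C)[C@H]1CC[C@@H]1[C@@]2(C)CCC(=O)C(C)(C)O[C@@H]2CC[C@]1(C)O | target

**Step count and risks**
Total steps: 24. Longest linear sequence: 21 (steps 1–15 and 19–24); the right-hand fragment takes steps 16–18.

Most likely to fail:

1. Step 21. The enol ether may lose its silyl group before carbon–carbon bond formation, or the epoxonium ion may collapse by elimination or hydride shift instead of being captured by carbon. The fallback sets out from 30 and returns at 32, and changes the carbon terminus to an allylsilane. CsF and PhNTf2 (DME, rt) should convert 30 with retention of geometry into the (Z)-enol triflate F1. Coupling with Me3SiCH2MgCl under Pd(PPh3)4 catalysis gives the (Z)-allylsilane F2. The same Me3SiOTf-triggered bis-epoxide cascade, now terminated by the more robust allylsilane, should give the 7-methylene tricycle F3 with the same ring order and the same sense at C5a, C6 and C9a. Dihydroxylation–periodate cleavage (OsO4 cat., NaIO4, 2,6-lutidine, dioxane/H2O) through the diol F4 then gives 32. The cyclohexylidene methylene is expected to react ahead of the hydroazulene methylene, which is flanked by a silyloxy carbon and a neopentyl-type carbon.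

2. Step 5. Facial discrimination between the methyl and silyloxy groups at the allylic quaternary carbon may be poor during alkene insertion. The fallback sets out from 7 (used as the mixture of C6a epimers) and returns at 9, replacing kinetic control by a stereoconvergent sequence. Deconjugative α-methylation (KOt-Bu, MeI, t-BuOH) through the potassium dienolate F5 gives the β,γ-unsaturated ketone F6, in which the ring-fusion stereocentre no longer exists. Bu4NF/AcOH frees the tertiary allylic alcohol F7. Hydroxyl-directed hydrogenation ([Ir(cod)(PCy3)(py)]PF6, H2, CH2Cl2) should deliver both hydrogens to the tetrasubstituted alkene from the hydroxyl face to give the cis-hydroxy ketone F8. TBSOTf/2,6-lutidine returns 9.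

3. Step 12. Protonation at C5 may occur from the wrong face, or the enolate may equilibrate before Mannich trapping. The fallback sets out from 16 and returns at 18, replacing substrate control by catalyst control. Copper hydride 1,4-hydrosilylation (Cu(OAc)2, DTBM-SEGPHOS of the enantiomer that matches the required face, PhMe2SiH, toluene) gives the dimethylphenylsilyl enol ether F9 with hydride delivered to C5. Eschenmoser's salt in CH2Cl2 then gives 18.

**Further compounds**
F1 | step 21 | (Z)-enol triflate of the bis-epoxy ketone | C=C1C(O[Si](C)(C)C(C)(C)C)C[C@@H]2[C@@H](CC[C@@]2(C)O[Si](C)(C)C(C)(C)C)C(C)(C)[C@H]1CC/C=C(\OS(=O)(=O)C(F)(F)F)CC[C@H]1O[C@]1(C)CC[C@H]1OC1(C)C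
F2 | step 21 | (Z)-allylsilane | C=C1C(O[Si](C)(C)C(C)(C)C)C[C@@H]2[C@@H](CC[C@@]2(C)O[Si](C)(C)C(C)(C)C)C(C)(C)[C@H]1CC/C=C(\C[Si](C)(C)C)CC[C@H]1O[C@]1(C)CC[C@H]1OC1(C)C
F3 | step 21 | 7-methylene-3-(trimethylsilyloxy)octahydro-1-benzoxepine tricycle | C=C1C(O[Si](C)(C)C(C)(C)C)C[C@@H]2[C@@H](CC[C@@]2(C)O[Si](C)(C)C(C)(C)C)C(C)(C)[C@H]1CC[C@@H]1[C@@]2(C)CC[C@@H](O[Si](C)(C)C)C(C)(C)O[C@@H]2CCC1=C
F4 | step 21 | 7-hydroxy-7-(hydroxymethyl) diol (not isolated; C7 undefined) | C=C1C(O[Si](C)(C)C(C)(C)C)C[C@@H]2[C@@H](CC[C@@]2(C)O[Si](C)(C)C(C)(C)C)C(C)(C)[C@H]1CC[C@@H]1[C@@]2(C)CC[C@@H](O[Si](C)(C)C)C(C)(C)O[C@@H]2CCC1(O)CO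
F5 | step 5 | potassium dienolate of 7 (not isolated) | [K]OC=1CC2=C(CC[C@@]2(C)O[Si](C)(C)C(C)(C)C)C=1C
F6 | step 5 | (4R)-4-(tert-butyldimethylsilyloxy)-1,1,4-trimethyl-1,4,5,6-tetrahydropentalen-2(3H)-one | O=C1CC2=C(CC[C@@]2(C)O[Si](C)(C)C(C)(C)C)C1(C)C
F7 | step 5 | (4R)-4-hydroxy-1,1,4-trimethyl-1,4,5,6-tetrahydropentalen-2(3H)-one | O=C1CC2=C(CC[C@@]2(C)O)C1(C)C
F8 | step 5 | (3aR,4R,6aR)-4-hydroxy-1,1,4-trimethylhexahydropentalen-2(1H)-one | O=C1C[C@@H]2[C@@H](CC[C@@]2(C)O)C1(C)C
F9 | step 12 | dimethylphenylsilyl enol ether of the 5-allyl ketone | C1=C(O[Si](C)(C)c3ccccc3)C[C@@H]2[C@@H](CC[C@@]2(C)O[Si](C)(C)C(C)(C)C)C(C)(C)[C@H]1CC=C
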